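**Plan**

Numbering used: oxane O1, C2 (trioxygenated aryl), C4 (OH), C6 (CH2CH2‑guaiacyl); target is the all‑equatorial (2S,4R,6S) isomer.
- Retrosynthesis cuts, in order: the three O–benzyl bonds; C6–H and C6–O1 (back to a cyclic methyl ketal, i.e. a δ‑hydroxy ketone); the guaiacyl C1–CH2 bond (aryl bromide + cyclopropanol); the cyclopropane (ester + EtMgBr); the C2–C3 aldol bond (aryl aldehyde + acetoacetate dienolate).
- Enabling feature: the benzylic CH2 of the guaiacyl arm is β to C6, the ring carbon next to O1. With C6 at the ketone level that CH2 is a homoenolate carbon, stored as a 1‑substituted cyclopropanol, so two carbons of electrophile type (aryl C–Br and ketone β‑carbon) are joined by polarity reversal.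
- Forward order: open chain first (aldol, anti‑diol, acetonide, cyclopropanol); the Pd coupling then joins the two aryl halves and releases the C6 ketone; the oxane ring is closed as a methyl ketal and reduced; debenzylation ends the route.
- Stereochemistry: C2 from a Ti/(S)‑BINOL vinylogous aldol; C4 from a hydroxyl‑directed 1,3‑anti reduction; C6 from axial hydride addition to the ring oxocarbenium ion (2,6‑cis).
- Helpers: the cyclopropane ring is consumed in step 6 and the C6 carbonyl oxidation level is removed in step 8.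

Key step: step 6

Assumption 1: the Ti–BINOL catalyst is taken to follow its usual sense with aromatic aldehydes ((S)‑BINOL, Si‑face attack, 5S); the configuration would be checked on 5 and (R)‑BINOL used if the sense were opposite.
Assumption 2: bromide 9 and diene 3 are taken as purchasable.

**Route**

Step 1
Reactants: 1 3,4-dihydroxy-5-methoxybenzaldehyde
Product: 2 3,4-bis(benzyloxy)-5-methoxybenzaldehyde
Conditions: BnBr (2.4 equiv), K2CO3, DMF, 60 °C
Reagents that add atoms: benzyl bromide, BrCc1ccccc1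
Why: Williamson O‑alkylation of both phenoxides by the benzylic bromide leaves the aldehyde untouched, and benzyl ethers should survive Grignard/Ti, Pd/carbonate and Lewis acid/silane before leaving by hydrogenolysis.

Step 2
Reactants: 2 3,4-bis(benzyloxy)-5-methoxybenzaldehyde; 3 1-methoxy-1,3-bis(trimethylsilyloxy)buta-1,3-diene
Product: 5 methyl (5S)-5-[3,4-bis(benzyloxy)-5-methoxyphenyl]-5-hydroxy-3-oxopentanoate, via bis-silyl aldol adduct 4 (not isolated)
Conditions: Ti(OiPr)4 (10 mol %), (S)-BINOL (10 mol %), 4 Å MS, THF, −78 °C to rt; then TFA, −78 °C to rt, aq. NaHCO3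
Reagents that add atoms: none
Why: Catalytic enantioselective vinylogous Mukaiyama aldol, in which the Ti(IV)–(S)‑BINOL complex activates the aldehyde and the γ‑carbon of the silyl dienolate should add to its Si face to set 5S (the future C2), the acidic work‑up removing both silyl groups.

Step 3
Reactants: 5 methyl (5S)-5-[3,4-bis(benzyloxy)-5-methoxyphenyl]-5-hydroxy-3-oxopentanoate
Product: 6 methyl (3S,5S)-5-[3,4-bis(benzyloxy)-5-methoxyphenyl]-3,5-dihydroxypentanoate
Conditions: Me4NBH(OAc)3, MeCN/AcOH (1:1), −30 °C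
Reagents that add atoms: none
Why: Evans–Saksena reduction, in which the C5 alkoxide binds boron and delivers hydride intramolecularly through a chair transition state to give the 1,3‑anti diol, setting 3S (the future C4 carbinol) while the ester is untouched.

Step 4
Reactants: 6 methyl (3S,5S)-5-[3,4-bis(benzyloxy)-5-methoxyphenyl]-3,5-dihydroxypentanoate
Product: 7 methyl 2-[(4S,6S)-6-[3,4-bis(benzyloxy)-5-methoxyphenyl]-2,2-dimethyl-1,3-dioxan-4-yl]acetate
Conditions: 2,2-dimethoxypropane, PPTS (cat.), CH2Cl2, rt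
Reagents that add atoms: 2,2-dimethoxypropane, COC(C)(C)OC
Why: Acid‑catalysed transketalisation masks both hydroxyl groups as the anti‑diol acetonide, so that neither consumes Grignard reagent in step 5 nor is oxidised by arylpalladium in step 6.

Step 5
Reactants: 7 methyl 2-[(4S,6S)-6-[3,4-bis(benzyloxy)-5-methoxyphenyl]-2,2-dimethyl-1,3-dioxan-4-yl]acetate
Product: 8 1-{[(4S,6S)-6-[3,4-bis(benzyloxy)-5-methoxyphenyl]-2,2-dimethyl-1,3-dioxan-4-yl]methyl}cyclopropan-1-ol
Conditions: EtMgBr (3 equiv), Ti(OiPr)4 (0.3 equiv), THF, 0 °C to rt; aq. NH4Cl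
Reagents that add atoms: ethylmagnesium bromide, CC[Mg]Br
Why: Kulinkovich cyclopropanation, in which the titanacyclopropane formed from two ethyl groups acts as a 1,2‑dicarbanion on the ester carbonyl to give the 1‑substituted cyclopropanol, the acetonide, benzyl ethers and both stereocentres being inert to Grignard/Ti(IV).

Step 6
Reactants: 8 1-{[(4S,6S)-6-[3,4-bis(benzyloxy)-5-methoxyphenyl]-2,2-dimethyl-1,3-dioxan-4-yl]methyl}cyclopropan-1-ol; 9 1-(benzyloxy)-4-bromo-2-methoxybenzene
Product: 10 4-[4-(benzyloxy)-3-methoxyphenyl]-1-[(4S,6S)-6-[3,4-bis(benzyloxy)-5-methoxyphenyl]-2,2-dimethyl-1,3-dioxan-4-yl]butan-2-one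
Conditions: Pd(OAc)2 (5 mol %), XPhos (10 mol %), Cs2CO3 (2 equiv), toluene, 80 °C
Reagents that add atoms: none
Why: Pd(0)/XPhos inserts into the C–Br bond of 9, the caesium cyclopropoxide of 8 displaces bromide on Pd(II), and strain‑driven β‑carbon elimination opens the three‑membered ring to a palladium homoenolate (Pd on a former cyclopropane CH2, the carbinol carbon now the ketone) that reductively eliminates to form the aryl–CH2 bond. The closest known reaction type is the palladium‑catalysed ring‑opening cross‑coupling of tertiary cyclopropanols with aryl bromides to β‑aryl ketones, a union of two carbons that are both electrophilic in conventional synthons. No ring is closed and no stereocentre is created; the cyclopropane is the only ring opened, and the dioxane stereocentres are remote from the reacting atoms and not epimerisable under carbonate. The step needs reductive elimination to outrun β‑hydride elimination to the vinyl ketone, which the bulky electron‑rich biaryl phosphine should secure, and regiochemistry of ring opening is not an issue because the two cyclopropane CH2 groups are equivalent. The acetonide keeps the benzylic and homobenzylic oxygens from being oxidised by the arylpalladium(II) species.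

Step 7
Reactants: 10 4-[4-(benzyloxy)-3-methoxyphenyl]-1-[(4S,6S)-6-[3,4-bis(benzyloxy)-5-methoxyphenyl]-2,2-dimethyl-1,3-dioxan-4-yl]butan-2-one
Product: 12 (2S,4S,6S)-2-{2-[4-(benzyloxy)-3-methoxyphenyl]ethyl}-6-[3,4-bis(benzyloxy)-5-methoxyphenyl]-2-methoxyoxan-4-ol, via dihydroxy ketone 11 (not isolated)
Conditions: PPTS (cat.), MeOH, rt
Reagents that add atoms: methanol, CO
Why: Acid‑catalysed methanolysis of the strained anti‑acetonide frees the diol, whose benzylic hydroxyl closes on the ketone (6‑exo‑trig hemiketalisation, then ketal exchange) to the cyclic methyl ketal, expected mainly as the axial‑methoxy anomer (anomeric effect), a centre that is erased in step 8.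

Step 8
Reactants: 12 (2S,4S,6S)-2-{2-[4-(benzyloxy)-3-methoxyphenyl]ethyl}-6-[3,4-bis(benzyloxy)-5-methoxyphenyl]-2-methoxyoxan-4-ol
Product: 13 (2S,4R,6S)-2-[3,4-bis(benzyloxy)-5-methoxyphenyl]-6-{2-[4-(benzyloxy)-3-methoxyphenyl]ethyl}oxan-4-ol
Conditions: Et3SiH (3 equiv), BF3·OEt2 (2 equiv), CH2Cl2/MeCN, −78 to −40 °C
Reagents that add atoms: none
Why: Reductive etherification, in which BF3 ionises the ketal to a ring oxocarbenium ion whose half‑chair carries the aryl and hydroxyl groups pseudo‑equatorial, and Et3SiH adds along the axial trajectory to place the arylethyl chain equatorial, setting 6S (2,6‑cis).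

Step 9
Reactants: 13 (2S,4R,6S)-2-[3,4-bis(benzyloxy)-5-methoxyphenyl]-6-{2-[4-(benzyloxy)-3-methoxyphenyl]ethyl}oxan-4-ol
Product: 14 (2S,4R,6S)-2-(3,4-dihydroxy-5-methoxyphenyl)-6-[2-(4-hydroxy-3-methoxyphenyl)ethyl]oxan-4-ol
Conditions: H2 (1 atm), 10% Pd/C, EtOAc/MeOH, rt, stopped at full conversion
Reagents that add atoms: none
Why: Catalytic hydrogenolysis cleaves the three aryl benzyl ethers much faster than the secondary cyclic benzylic C2–O1 bond, so the oxane and its three stereocentres should remain intact.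

**Compound list**

1 | 3,4-dihydroxy-5-methoxybenzaldehyde | COc1cc(C=O)cc(O)c1O | starting material
2 | 3,4-bis(benzyloxy)-5-methoxybenzaldehyde | COc1cc(C=O)cc(OCc2ccccc2)c1OCc1ccccc1 | intermediate
3 | 1-methoxy-1,3-bis(trimethylsilyloxy)buta-1,3-diene (ketene acetal geometry as supplied, lost in the reaction) | COC(O[Si](C)(C)C)=CC(=C)O[Si](C)(C)C | starting material
4 | methyl (5S)-5-[3,4-bis(benzyloxy)-5-methoxyphenyl]-3,5-bis(trimethylsilyloxy)pent-2-enoate (bis-silyl aldol adduct, not isolated; E/Z mixture expected, both converge on 5) | COC(=O)C=C(O[Si](C)(C)C)C[C@@H](c1cc(OCc2ccccc2)c(OCc2ccccc2)c(OC)c1)O[Si](C)(C)C | intermediate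
5 | methyl (5S)-5-[3,4-bis(benzyloxy)-5-methoxyphenyl]-5-hydroxy-3-oxopentanoate | COC(=O)CC(=O)C[C@@H](c1cc(OCc2ccccc2)c(OCc2ccccc2)c(OC)c1)O | intermediate
6 | methyl (3S,5S)-5-[3,4-bis(benzyloxy)-5-methoxyphenyl]-3,5-dihydroxypentanoate | COC(=O)C[C@@H](O)C[C@@H](c1cc(OCc2ccccc2)c(OCc2ccccc2)c(OC)c1)O | intermediate
7 | methyl 2-[(4S,6S)-6-[3,4-bis(benzyloxy)-5-methoxyphenyl]-2,2-dimethyl-1,3-dioxan-4-yl]acetate | COC(=O)C[C@@H]1C[C@@H](c2cc(OCc3ccccc3)c(OCc3ccccc3)c(OC)c2)OC(C)(C)O1 | intermediate
8 | 1-{[(4S,6S)-6-[3,4-bis(benzyloxy)-5-methoxyphenyl]-2,2-dimethyl-1,3-dioxan-4-yl]methyl}cyclopropan-1-ol | OC1(C[C@@H]2C[C@@H](c3cc(OCc4ccccc4)c(OCc4ccccc4)c(OC)c3)OC(C)(C)O2)CC1 | intermediate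
9 | 1-(benzyloxy)-4-bromo-2-methoxybenzene | COc1cc(Br)ccc1OCc1ccccc1 | starting material
10 | 4-[4-(benzyloxy)-3-methoxyphenyl]-1-[(4S,6S)-6-[3,4-bis(benzyloxy)-5-methoxyphenyl]-2,2-dimethyl-1,3-dioxan-4-yl]butan-2-one | COc1cc(CCC(=O)C[C@@H]2C[C@@H](c3cc(OCc4ccccc4)c(OCc4ccccc4)c(OC)c3)OC(C)(C)O2)ccc1OCc1ccccc1 | intermediate
11 | (5S,7S)-1-[4-(benzyloxy)-3-methoxyphenyl]-7-[3,4-bis(benzyloxy)-5-methoxyphenyl]-5,7-dihydroxyheptan-3-one (not isolated in the main route) | COc1cc(CCC(=O)C[C@@H](O)C[C@@H](c2cc(OCc3ccccc3)c(OCc3ccccc3)c(OC)c2)O)ccc1OCc1ccccc1 | intermediate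
12 | (2S,4S,6S)-2-{2-[4-(benzyloxy)-3-methoxyphenyl]ethyl}-6-[3,4-bis(benzyloxy)-5-methoxyphenyl]-2-methoxyoxan-4-ol | COc1cc(CC[C@@]2(OC)C[C@@H](O)C[C@@H](c3cc(OCc4ccccc4)c(OCc4ccccc4)c(OC)c3)O2)ccc1OCc1ccccc1 | intermediate
13 | (2S,4R,6S)-2-[3,4-bis(benzyloxy)-5-methoxyphenyl]-6-{2-[4-(benzyloxy)-3-methoxyphenyl]ethyl}oxan-4-ol | COc1cc(CC[C@H]2C[C@@H](O)C[C@@H](c3cc(OCc4ccccc4)c(OCc4ccccc4)c(OC)c3)O2)ccc1OCc1ccccc1 | intermediate
14 | (2S,4R,6S)-2-(3,4-dihydroxy-5-methoxyphenyl)-6-[2-(4-hydroxy-3-methoxyphenyl)ethyl]oxan-4-ol | COc1cc(CC[C@H]2C[C@@H](O)C[C@@H](c3cc(O)c(O)c(OC)c3)O2)ccc1O | target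

**Step count**

Total steps: 9. Longest linear sequence: 9 (1 to 14); bromide 9 enters at step 6.

**Steps most likely to fail, with fallbacks**

Step 6. β‑Hydride elimination from the palladium homoenolate may outrun reductive elimination, or the carbonate base may expel the acetonide oxygen β to the new ketone. The fallback sets out from cyclopropanol 8 and comes back at ketone 10. The ring would be opened oxidatively (Pd(OAc)2 cat., pyridine, O2, toluene, 80 °C) to the vinyl ketone 1-[(4S,6S)-6-[3,4-bis(benzyloxy)-5-methoxyphenyl]-2,2-dimethyl-1,3-dioxan-4-yl]but-3-en-2-one F1. The aryl–CH2 bond would then be made with normal polarity by Rh(I)‑catalysed 1,4‑addition of [4-(benzyloxy)-3-methoxyphenyl]boronic acid (Rh(acac)(CO)2, dppb, aq. MeOH, 50 °C), which should give 10.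

Step 2. The electron‑rich, hindered aldehyde may react sluggishly and with eroded enantioselectivity. The fallback sets out from aldehyde 2 and comes back at keto ester 5. An auxiliary‑controlled acetate aldol with the chlorotitanium enolate of (R)-3-acetyl-4-isopropyl-1,3-thiazolidine-2-thione (TiCl4, iPr2NEt, CH2Cl2, −78 °C; chelated chair transition state) should give (3S)-3-[3,4-bis(benzyloxy)-5-methoxyphenyl]-3-hydroxy-1-[(4R)-4-isopropyl-2-thioxo-1,3-thiazolidin-3-yl]propan-1-one F2, the minor diastereomer being removed by chromatography. Acyl transfer to the magnesium enolate of potassium methyl malonate (MgCl2, imidazole, THF, rt) with decarboxylation should then give 5.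

Step 8. Ionisation of the electron‑rich benzylic C2–O1 bond under the Lewis acid may lead to ring opening and over‑reduction, or hydride addition may lose its axial preference. The fallback sets out from ketone 10 and comes back at 13, closing the ring at the other C–O bond. Aqueous AcOH would hydrolyse the acetonide to dihydroxy ketone 11, here isolated. A second hydroxyl‑directed anti reduction (Me4NBH(OAc)3, MeCN/AcOH, −30 °C) should give (3S,5R,7S)-1-[4-(benzyloxy)-3-methoxyphenyl]-7-[3,4-bis(benzyloxy)-5-methoxyphenyl]heptane-3,5,7-triol F3. Catalytic acid (Re2O7 or TsOH, CH2Cl2, rt) should then effect dehydrative cyclisation through the stabilised benzylic cation, under thermodynamic control, to the all‑equatorial oxane 13.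

**Further compounds**

F1 | step 6 | 1-[(4S,6S)-6-[3,4-bis(benzyloxy)-5-methoxyphenyl]-2,2-dimethyl-1,3-dioxan-4-yl]but-3-en-2-one | C=CC(=O)C[C@@H]1C[C@@H](c2cc(OCc3ccccc3)c(OCc3ccccc3)c(OC)c2)OC(C)(C)O1
F2 | step 2 | (3S)-3-[3,4-bis(benzyloxy)-5-methoxyphenyl]-3-hydroxy-1-[(4R)-4-isopropyl-2-thioxo-1,3-thiazolidin-3-yl]propan-1-one | S=C1SC[C@@H](C(C)C)N1C(=O)C[C@@H](c1cc(OCc2ccccc2)c(OCc2ccccc2)c(OC)c1)O
F3 | step 8 | (3S,5R,7S)-1-[4-(benzyloxy)-3-methoxyphenyl]-7-[3,4-bis(benzyloxy)-5-methoxyphenyl]heptane-3,5,7-triol | COc1cc(CC[C@H](O)C[C@@H](O)C[C@@H](c2cc(OCc3ccccc3)c(OCc3ccccc3)c(OC)c2)O)ccc1OCc1ccccc1
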